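**Retrosynthetic overview** (locants follow the benzo[7]annulene numbering of the target: C1 = CH2, C2 = ketone, C3–Me, C4, C4a, C5 = CMe2, C6, C7, C8, C9–Me, C9a)

1. Target ⇐ 6,7-diol (double angeloylation) ⇐ O-bridged cage enone, by SmI2 scission of the O–C1 bond (α to the C2 ketone) after a rhodium-mediated shift of an exocyclic methylene into the C3=C4 position.
2. Cage ⇐ monocyclic cycloheptadienyl keto aldehyde, by an intramolecular carbonyl–diene oxa-[4+2] cycloaddition that forms C1–C9a and O–C7 together; the six-membered carbocycle and a temporary O-bridge close in one operation.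
3. Enabling feature: on the seven-membered ring, O-7 and the C9a–C1 bond are cis and 1,4-related across the C8=C9 double bond, and C1 is α to the C2 carbonyl; joining O-7 to C1 gives a 3,6-dihydro-2H-pyran (retron of a C1=O carbonyl plus the C7=C8–C9=C9a diene), and that C1–O bond is reductively removable.
4. Cycloheptadiene ⇐ ring-closing metathesis (C7=C8) of a triene ⇐ (Z)-iodoalkene Wittig/Stille on a lactol ⇐ γ-lactone. Stereo-relay: asymmetric vinylation sets C6; lactone alkylation then kinetic protonation sets C4a; the cycloaddition sets C9a and C7.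
5. Ring order: temporary γ-lactone → seven-membered carbocycle (step 8) → six-membered carbocycle plus O-bridge (step 11) → bridge excised (step 13).

Key step: step 11

Remark on the chemistry: the C3=C4 enone is carried through the cycloaddition as its exocyclic-methylene isomer, because only an sp3 C4 can be attached to C4a by enolate alkylation; Zn(CH=CH2)2 is taken as a stock reagent prepared beforehand from CH2=CHMgBr and ZnCl2.

**Step 1**
Reactants: 1 methyl 3,3-dimethylpent-4-enoate
Product: 3 methyl 3,3-dimethyl-4-oxobutanoate, via ozonide 2 (not isolated)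
Conditions: O3, CH2Cl2, −78 °C; then Me2S, −78 → 23 °C
Reagents that add atoms: ozone, [O-][O+]=O
Why: Ozonolysis with reductive work-up should cleave the only C=C bond to the non-enolisable neopentyl aldehyde and leave the ester untouched.

**Step 2**
Reactants: 3 methyl 3,3-dimethyl-4-oxobutanoate
Product: 5 (5S)-5-ethenyl-4,4-dimethyloxolan-2-one, via hydroxy ester 4 (not isolated)
Conditions: Zn(CH=CH2)2 (1.5 equiv), (−)-MIB [(2S)-3-exo-morpholinoisoborneol] (10 mol %), toluene, −20 → 0 °C; aq. NH4Cl; then p-TsOH·H2O (5 mol %), CH2Cl2, 23 °C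
Reagents that add atoms: divinylzinc, C=C[Zn]C=C
Why: Amino-alcohol-catalysed enantioselective alkenylzinc addition to the α-quaternary aldehyde should deliver vinyl to the Si face (the sense this ligand antipode is expected to give with simple aldehydes) and so set the C6 carbinol centre (S here, 6R in the target once the CIP priorities change), after which the γ-hydroxy ester lactonises readily under the Thorpe–Ingold effect.

**Step 3**
Reactants: 5 (5S)-5-ethenyl-4,4-dimethyloxolan-2-one
Product: 7 (3S,5S)-3-(2-bromoprop-2-en-1-yl)-5-ethenyl-4,4-dimethyloxolan-2-one (3,5-trans), via lithium enolate 6 (not isolated)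
Conditions: LiN(i-Pr)2 (1.1 equiv), THF, −78 °C; then 2,3-dibromopropene, DMPU, −78 → −40 °C
Reagents that add atoms: 2,3-dibromopropene, BrCC(Br)=C
Why: Alkylation of the lithium lactone enolate with the allylic bromide (SN2) should occur on the face away from the C5 vinyl group and the pseudo-axial C4 methyl group, giving the trans lactone and introducing C4 together with C3 as a vinyl bromide whose methylene carbon is the future C3 methyl group.

**Step 4**
Reactants: 7 (3S,5S)-3-(2-bromoprop-2-en-1-yl)-5-ethenyl-4,4-dimethyloxolan-2-one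
Product: 9 (3R,5S)-3-(2-bromoprop-2-en-1-yl)-5-ethenyl-4,4-dimethyloxolan-2-one (3,5-cis), via lithium enolate 8 (not isolated)
Conditions: LiN(i-Pr)2 (1.2 equiv), THF, −78 °C; then AcOH in THF, −78 °C
Reagents that add atoms: none
Why: Re-enolisation and kinetic protonation on the same less hindered face should invert the C4a centre to the cis lactone (also the expected thermodynamic isomer), which corresponds to the trans relationship between the C4a side chain and O-6 once C7 rather than oxygen is the ring member.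

**Step 5**
Reactants: 9 (3R,5S)-3-(2-bromoprop-2-en-1-yl)-5-ethenyl-4,4-dimethyloxolan-2-one
Product: 10 (3R,5S)-3-(2-bromoprop-2-en-1-yl)-5-ethenyl-4,4-dimethyloxolan-2-ol (anomeric mixture)
Conditions: i-Bu2AlH (1.1 equiv), CH2Cl2, −78 °C; Rochelle-salt work-up
Reagents that add atoms: none
Why: Partial reduction of the γ-lactone with i-Bu2AlH at low temperature should stop at the lactol because the tetrahedral aluminium acetal does not collapse before work-up; no stereocentre is touched.

**Step 6**
Reactants: 10 (3R,5S)-3-(2-bromoprop-2-en-1-yl)-5-ethenyl-4,4-dimethyloxolan-2-ol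
Product: 11 (3S,5S,6Z)-5-(2-bromoprop-2-en-1-yl)-7-iodo-4,4-dimethylocta-1,6-dien-3-ol
Conditions: [Ph3PEt]I, n-BuLi, THF, 23 °C; I2, −78 °C; NaN(SiMe3)2, −20 °C (3 equiv of ylide); then 10, −78 → 0 °C
Reagents that add atoms: (1-iodoethylidene)triphenylphosphorane, made in the flask, CC(I)=P(c1ccccc1)(c1ccccc1)c1ccccc1
Why: Wittig olefination of the open hydroxy-aldehyde form of the lactol with the α-iodo ylide (Stork–Zhao olefination) should give the (Z)-2-iodoalkene with iodine cis to C4a, which fixes the geometry of the future C9=C9a ring alkene.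

**Step 7**
Reactants: 11 (3S,5S,6Z)-5-(2-bromoprop-2-en-1-yl)-7-iodo-4,4-dimethylocta-1,6-dien-3-ol
Product: 12 (3S,5S,6Z)-5-(2-bromoprop-2-en-1-yl)-4,4,7-trimethylnona-1,6,8-trien-3-ol
Conditions: CH2=CHSnBu3 (1.2 equiv), Pd2(dba)3 (2.5 mol %), AsPh3 (20 mol %), NMP, 23 °C
Reagents that add atoms: tributyl(vinyl)stannane, C=C[Sn](CCCC)(CCCC)CCCC
Why: Stille cross-coupling should replace iodine by vinyl with retention of alkene geometry, the alkenyl iodide adding oxidatively to zerovalent palladium at 23 °C far faster than the 2-bromoalkene.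

**Step 8**
Reactants: 12 (3S,5S,6Z)-5-(2-bromoprop-2-en-1-yl)-4,4,7-trimethylnona-1,6,8-trien-3-ol
Product: 13 (1S,6S)-6-(2-bromoprop-2-en-1-yl)-4,7,7-trimethylcyclohepta-2,4-dien-1-ol
Conditions: second-generation Grubbs catalyst RuCl2(=CHPh)(H2IMes)(PCy3) (5 mol %), CH2Cl2 (2 mM), 40 °C
Reagents that add atoms: none
Why: Ring-closing metathesis between the two monosubstituted alkene termini should close the seven-membered ring as the cis,cis-1,3-diene with loss of ethene, the trisubstituted alkene and the 2-bromoalkene being too hindered or too electron-poor to compete.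

**Step 9**
Reactants: 13 (1S,6S)-6-(2-bromoprop-2-en-1-yl)-4,7,7-trimethylcyclohepta-2,4-dien-1-ol
Product: 15 1-[(tert-butyldimethylsilyl)oxy]-3-{[(1S,6S)-6-hydroxy-3,7,7-trimethylcyclohepta-2,4-dien-1-yl]methyl}but-3-en-2-one, via dilithio species 14 (not isolated)
Conditions: t-BuLi (3.1 equiv), Et2O, −78 °C; then TBSOCH2C(O)N(OMe)Me, −78 → 0 °C; aq. NH4Cl
Reagents that add atoms: 2-[(tert-butyldimethylsilyl)oxy]-N-methoxy-N-methylacetamide, CON(C)C(=O)CO[Si](C)(C)C(C)(C)C
Why: Bromine–lithium exchange (after deprotonation of the hydroxyl) should give the alkenyllithium, which adds once to the Weinreb amide because the chelated tetrahedral intermediate survives until work-up (Weinreb ketone synthesis), completing C2 and C1 at the α-ketol oxidation level.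

**Step 10**
Reactants: 15 1-[(tert-butyldimethylsilyl)oxy]-3-{[(1S,6S)-6-hydroxy-3,7,7-trimethylcyclohepta-2,4-dien-1-yl]methyl}but-3-en-2-one
Product: 16 1-hydroxy-3-{[(1S,6S)-6-hydroxy-3,7,7-trimethylcyclohepta-2,4-dien-1-yl]methyl}but-3-en-2-one
Conditions: HF·pyridine, pyridine, THF, 0 °C
Reagents that add atoms: none
Why: Fluoride-mediated desilylation under pyridine buffering should free the primary α-ketol without ionising the dienylic C6 alcohol or adding to the methylene ketone.

**Step 11**
Reactants: 16 1-hydroxy-3-{[(1S,6S)-6-hydroxy-3,7,7-trimethylcyclohepta-2,4-dien-1-yl]methyl}but-3-en-2-one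
Product: 18 (1S,4aS,6R,7R,9aR)-6-hydroxy-5,5,9-trimethyl-3-methylidene-1,3,4,4a,5,6,7,9a-octahydro-2H-1,7-epoxybenzo[7]annulen-2-one, via keto aldehyde 17 (not isolated)
Conditions: Cu(OAc)2 (20 mol %), O2 (1 atm), 4 Å molecular sieves, MeCN, 23 °C; then solvent exchange to toluene, 90 °C
Reagents that add atoms: none
Why: Copper-catalysed aerobic oxidation of the α-ketol (enediolate oxidation, which leaves the isolated C6 alcohol alone) should unveil the 2-oxo-aldehyde, whose C1=O then adds as the 2π component across C9a and C7 of the s-cis-locked C7=C8–C9=C9a diene in a concerted, asynchronous oxa-[4+2] (hetero-Diels–Alder) cycloaddition, the closest known type being the thermal carbonyl–diene cycloaddition of glyoxal- and glyoxylate-type aldehydes with 1,3-dienes, here in its intramolecular, tether-fused form. Two rings close: the six-membered carbocycle C1–C2–C3–C4–C4a–C9a through the new C1–C9a bond (exo with respect to the C9a=C9 bond, four-atom tether anchored at C4a) and the dihydropyran ring O–C1–C9a–C9=C8–C7 through the new O–C7 bond, which becomes the two-atom bridge of a 2-oxabicyclo[3.2.2]nonene. C9a is set by the C4a stereocentre, because the short tether can only reach the diene face that carries the C4a side chain (cis ring fusion); C7 follows from suprafacial addition to the diene (oxygen on the same face as C1, hence trans to the C6 hydroxyl); C1, with its hydrogen toward the alkene bridge, is a temporary stereocentre erased in step 13. Regioselectivity (carbon to C9a, oxygen to C7) is secured by the tether length and reinforced electronically, since C9a is the nucleophilic terminus of the 2-methyl-substituted diene and C1 the electrophilic end of the carbonyl, and the aldehyde reacts in preference to the flanked ketone. The competing carbonyl–ene pathway is disfavoured by the cisoid cyclic diene and the absence of a strong Lewis acid, and the methylene ketone cannot serve as an all-carbon dienophile because its link to C4a is too short.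

**Step 12**
Reactants: 18 (1S,4aS,6R,7R,9aR)-6-hydroxy-5,5,9-trimethyl-3-methylidene-1,3,4,4a,5,6,7,9a-octahydro-2H-1,7-epoxybenzo[7]annulen-2-one
Product: 19 (1S,4aS,6R,7R,9aR)-6-hydroxy-3,5,5,9-tetramethyl-1,4a,5,6,7,9a-hexahydro-2H-1,7-epoxybenzo[7]annulen-2-one
Conditions: RhCl3·3H2O (5 mol %), EtOH, 70 °C
Reagents that add atoms: none
Why: Rhodium-hydride-mediated alkene isomerisation (hydrometalation/β-hydride elimination) should move the exocyclic methylene into the ring to give the conjugated, trisubstituted C3=C4 enone as the thermodynamic product, while the C8=C9 bond cannot migrate toward either bridgehead and the cis ring fusion at C4a is held by the cage.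

**Step 13**
Reactants: 19 (1S,4aS,6R,7R,9aR)-6-hydroxy-3,5,5,9-tetramethyl-1,4a,5,6,7,9a-hexahydro-2H-1,7-epoxybenzo[7]annulen-2-one
Product: 20 (4aS,6R,7R,9aR)-6,7-dihydroxy-3,5,5,9-tetramethyl-1,4a,5,6,7,9a-hexahydro-2H-benzo[7]annulen-2-one
Conditions: SmI2 (2.5 equiv), THF–MeOH (10:1), −78 °C
Reagents that add atoms: none
Why: Single-electron reduction of the C2 ketone by SmI2 should expel the α-oxygen substituent at C1 (reductive cleavage of an α-alkoxy ketone), and protonation of the resulting cross-conjugated samarium dienolate at C1 by methanol should give the C1 methylene and free the 7-hydroxyl with its configuration untouched, removing the temporary O-bridge.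

**Step 14**
Reactants: 20 (4aS,6R,7R,9aR)-6,7-dihydroxy-3,5,5,9-tetramethyl-1,4a,5,6,7,9a-hexahydro-2H-benzo[7]annulen-2-one
Product: 21 (4aS,6R,7R,9aR)-3,5,5,9-tetramethyl-2-oxo-2,4a,5,6,7,9a-hexahydro-1H-benzo[7]annulene-6,7-diyl bis[(2Z)-2-methylbut-2-enoate]
Conditions: angelic acid (4 equiv), 2,4,6-trichlorobenzoyl chloride (4 equiv), Et3N (8 equiv), toluene, 23 °C; then 20, toluene, 80 °C
Reagents that add atoms: angelic acid (used as its 2,4,6-trichlorobenzoic mixed anhydride), C/C=C(/C)C(=O)O
Why: Acylation of both secondary hydroxyls by the preformed angelic 2,4,6-trichlorobenzoic mixed anhydride without a nucleophilic catalyst (Yamaguchi-type esterification) should install the two (Z)-2-methylbut-2-enoates without isomerisation to tiglates, giving the target.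

**Compound list**
1 | methyl 3,3-dimethylpent-4-enoate | C=CC(C)(C)CC(=O)OC | starting material
2 | methyl 3-methyl-3-(1,2,4-trioxolan-3-yl)butanoate (ozonide) | COC(=O)CC(C)(C)C1OCOO1 | intermediate
3 | methyl 3,3-dimethyl-4-oxobutanoate | COC(=O)CC(C)(C)C=O | intermediate
4 | methyl (4S)-4-hydroxy-3,3-dimethylhex-5-enoate | COC(=O)CC(C)(C)[C@@H](O)C=C | intermediate
5 | (5S)-5-ethenyl-4,4-dimethyloxolan-2-one | C=C[C@@H]1OC(=O)CC1(C)C | intermediate
6 | lithium enolate of 5 | C=C[C@@H]1OC(O[Li])=CC1(C)C | intermediate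
7 | (3S,5S)-3-(2-bromoprop-2-en-1-yl)-5-ethenyl-4,4-dimethyloxolan-2-one (trans) | C=C[C@@H]1OC(=O)[C@@H](CC(Br)=C)C1(C)C | intermediate
8 | lithium enolate of 7 | C=C[C@@H]1OC(O[Li])=C(CC(Br)=C)C1(C)C | intermediate
9 | (3R,5S)-3-(2-bromoprop-2-en-1-yl)-5-ethenyl-4,4-dimethyloxolan-2-one (cis) | C=C[C@@H]1OC(=O)[C@H](CC(Br)=C)C1(C)C | intermediate
10 | (3R,5S)-3-(2-bromoprop-2-en-1-yl)-5-ethenyl-4,4-dimethyloxolan-2-ol (anomers) | C=C[C@@H]1OC(O)[C@H](CC(Br)=C)C1(C)C | intermediate
11 | (3S,5S,6Z)-5-(2-bromoprop-2-en-1-yl)-7-iodo-4,4-dimethylocta-1,6-dien-3-ol | C=C[C@H](O)C(C)(C)[C@@H](CC(Br)=C)/C=C(/C)I | intermediate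
12 | (3S,5S,6Z)-5-(2-bromoprop-2-en-1-yl)-4,4,7-trimethylnona-1,6,8-trien-3-ol | C=C[C@H](O)C(C)(C)[C@@H](CC(Br)=C)/C=C(/C)C=C | intermediate
13 | (1S,6S)-6-(2-bromoprop-2-en-1-yl)-4,7,7-trimethylcyclohepta-2,4-dien-1-ol | C=C(Br)C[C@H]1C=C(C)C=C[C@H](O)C1(C)C | intermediate
14 | dilithio species of 13 (lithium alkoxide and 2-lithioalkene) | [Li]C(=C)C[C@H]1C=C(C)C=C[C@H](O[Li])C1(C)C | intermediate
15 | 1-[(tert-butyldimethylsilyl)oxy]-3-{[(1S,6S)-6-hydroxy-3,7,7-trimethylcyclohepta-2,4-dien-1-yl]methyl}but-3-en-2-one | CC(C)(C)[Si](C)(C)OCC(=O)C(=C)C[C@H]1C=C(C)C=C[C@H](O)C1(C)C | intermediate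
16 | 1-hydroxy-3-{[(1S,6S)-6-hydroxy-3,7,7-trimethylcyclohepta-2,4-dien-1-yl]methyl}but-3-en-2-one | OCC(=O)C(=C)C[C@H]1C=C(C)C=C[C@H](O)C1(C)C | intermediate
17 | 3-{[(1S,6S)-6-hydroxy-3,7,7-trimethylcyclohepta-2,4-dien-1-yl]methyl}-2-oxobut-3-enal | O=CC(=O)C(=C)C[C@H]1C=C(C)C=C[C@H](O)C1(C)C | intermediate
18 | (1S,4aS,6R,7R,9aR)-6-hydroxy-5,5,9-trimethyl-3-methylidene-1,3,4,4a,5,6,7,9a-octahydro-2H-1,7-epoxybenzo[7]annulen-2-one | O1[C@@H]2C=C(C)[C@@H]3[C@H]1C(=O)C(=C)C[C@@H]3C(C)(C)[C@H]2O | intermediate
19 | (1S,4aS,6R,7R,9aR)-6-hydroxy-3,5,5,9-tetramethyl-1,4a,5,6,7,9a-hexahydro-2H-1,7-epoxybenzo[7]annulen-2-one | O1[C@@H]2C=C(C)[C@@H]3[C@H]1C(=O)C(C)=C[C@@H]3C(C)(C)[C@H]2O | intermediate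
20 | (4aS,6R,7R,9aR)-6,7-dihydroxy-3,5,5,9-tetramethyl-1,4a,5,6,7,9a-hexahydro-2H-benzo[7]annulen-2-one | O[C@@H]1C=C(C)[C@@H]2CC(=O)C(C)=C[C@@H]2C(C)(C)[C@H]1O | intermediate
21 | (4aS,6R,7R,9aR)-3,5,5,9-tetramethyl-2-oxo-2,4a,5,6,7,9a-hexahydro-1H-benzo[7]annulene-6,7-diyl bis[(2Z)-2-methylbut-2-enoate] | C/C=C(/C)C(=O)O[C@@H]1C=C(C)[C@@H]2CC(=O)C(C)=C[C@@H]2C(C)(C)[C@H]1OC(=O)/C(C)=C\C | target

**Totals and risks**

Total step count: 14. Longest linear sequence: 14 steps (a single linear chain from 1).

Steps most likely to fail, in order of risk: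

Step 11. The cross-conjugated methylene keto aldehyde 17 may be consumed by intermolecular hetero-Diels–Alder dimerisation, by conjugate additions, or by a carbonyl–ene reaction with the C9 methyl group faster than it cyclises. The fallback sets out from 16 and returns at 19; it removes the acceptor alkene before the cycloaddition and creates the enone by oxidation afterwards. Conjugate reduction of 16 with [(Ph3P)CuH]6 should give the saturated ketol F1 (both C3 epimers). Copper-catalysed aerobic oxidation as in step 11 should give the saturated keto aldehyde F2, which on heating in toluene should cyclise to the saturated cage ketone F3. TMSOTf/Et3N should then give the thermodynamic C2=C3 silyl enol ether, also silylated at O-6, F4. Saegusa–Ito oxidation with Pd(OAc)2 in MeCN should give the cage enone silyl ether F5, and citric acid in methanol returns 19.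

Step 13. Conjugate reduction of the enone or ketyl coupling may compete with scission of the C1–O bond. The fallback sets out from 19 and returns at 20; both reductions are driven to completion and the enone is restored. SmI2 in excess with HMPA and t-BuOH should give the saturated ketone diol F6. TMSOTf/Et3N should give the tris-silyl compound F7 (silyl enol ether toward C3), Pd(OAc)2 in MeCN the bis-silyl enone F8, and citric acid in methanol returns 20.

Step 6. The gem-dimethyl lactol may open too slowly, so that the basic ylide epimerises C4a or eliminates HBr before olefination occurs. The fallback sets out from 9 and returns at 11. Aminolysis of 9 with MeNH(OMe)·HCl/i-PrMgCl should give the hydroxy Weinreb amide F9, and TESOTf/2,6-lutidine its silyl ether F10. i-Bu2AlH at −78 °C should give the open aldehyde F11, the same α-iodo ylide the silyl-protected iodoalkene F12, and HF·pyridine returns 11.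

**Further compounds**
F1 | step 11 | 1-hydroxy-3-{[(1S,6S)-6-hydroxy-3,7,7-trimethylcyclohepta-2,4-dien-1-yl]methyl}butan-2-one (C3 epimers) | OCC(=O)C(C)C[C@H]1C=C(C)C=C[C@H](O)C1(C)C
F2 | step 11 | 3-{[(1S,6S)-6-hydroxy-3,7,7-trimethylcyclohepta-2,4-dien-1-yl]methyl}-2-oxobutanal (C3 epimers) | O=CC(=O)C(C)C[C@H]1C=C(C)C=C[C@H](O)C1(C)C
F3 | step 11 | saturated cage ketone: 3,4-dihydro analogue of 19 (C3 epimers) | O1[C@@H]2C=C(C)[C@@H]3[C@H]1C(=O)C(C)C[C@@H]3C(C)(C)[C@H]2O
F4 | step 11 | C2=C3 trimethylsilyl enol ether of F3 with 6-O-trimethylsilyl ether | O1[C@@H]2C=C(C)[C@@H]3[C@H]1C(O[Si](C)(C)C)=C(C)C[C@@H]3C(C)(C)[C@H]2O[Si](C)(C)C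
F5 | step 11 | 6-O-trimethylsilyl ether of 19 | O1[C@@H]2C=C(C)[C@@H]3[C@H]1C(=O)C(C)=C[C@@H]3C(C)(C)[C@H]2O[Si](C)(C)C
F6 | step 13 | 3,4-dihydro analogue of 20 (saturated ketone diol, C3 epimers) | O[C@@H]1C=C(C)[C@@H]2CC(=O)C(C)C[C@@H]2C(C)(C)[C@H]1O
F7 | step 13 | C2=C3 trimethylsilyl enol ether of F6 with 6-O- and 7-O-trimethylsilyl ethers | C[Si](C)(C)O[C@@H]1C=C(C)[C@@H]2CC(O[Si](C)(C)C)=C(C)C[C@@H]2C(C)(C)[C@H]1O[Si](C)(C)C
F8 | step 13 | 6,7-bis(O-trimethylsilyl) ether of 20 | C[Si](C)(C)O[C@@H]1C=C(C)[C@@H]2CC(=O)C(C)=C[C@@H]2C(C)(C)[C@H]1O[Si](C)(C)C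
F9 | step 6 | (2R,4S)-2-(2-bromoprop-2-en-1-yl)-4-hydroxy-N-methoxy-N,3,3-trimethylhex-5-enamide | C=C[C@H](O)C(C)(C)[C@@H](CC(Br)=C)C(=O)N(C)OC
F10 | step 6 | 4-O-triethylsilyl ether of F9 | C=C[C@H](O[Si](CC)(CC)CC)C(C)(C)[C@@H](CC(Br)=C)C(=O)N(C)OC
F11 | step 6 | (2R,4S)-2-(2-bromoprop-2-en-1-yl)-3,3-dimethyl-4-[(triethylsilyl)oxy]hex-5-enal | C=C[C@H](O[Si](CC)(CC)CC)C(C)(C)[C@@H](CC(Br)=C)C=O
F12 | step 6 | 3-O-triethylsilyl ether of 11 | C=C[C@H](O[Si](CC)(CC)CC)C(C)(C)[C@@H](CC(Br)=C)/C=C(/C)I
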